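## The problem

Lignan numbering is used: C7 = oxolane C2 (bears a guaiacyl ring), C8 = C3 (bears C9H2OH), C8' = C4 (bears the carbinol C7'), C9' = the ring CH2 (C5), O9' = the ring oxygen, O7' = the carbinol oxygen.

- The target has one oxolane ring (O9'–C7–C8–C8'–C9') and four contiguous stereocentres on the chain C7(S)–C8(R)–C8'(S)–C7'(S). The three ring substituents are all-trans, and two identical 4-hydroxy-3-methoxyphenyl groups end the chain.
- The ring centres can control each other, because each substituent avoids its neighbour. C7' lies outside the ring on a freely rotating bond, so C7' and the absolute configuration are the hard part.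
- Both benzylic C–O bonds (C7–O9' and C7'–O7') stand para to a free phenol and ionise to p-quinone methides with acid, hot base or oxidants. The results are epimerisation, irreversible Friedel–Crafts closure to an aryltetralin or, under H2/Pd, hydrogenolysis, so late Lewis acid/hydride deoxygenations and harsh deprotections are excluded.
- The feature that makes the key step possible: C8 and C8' carry the same two arms, one CH2–O and one ArCH–O, in mirror-image sense (R and S). Only the choice of the oxygen bound to C7 breaks the symmetry.
- If C7 is bound to O7' instead of O9', the ring becomes O7'–C7–C8–C8'–C7'. The compound is then the all-cis 2,5-diaryl-3,4-bis(hydroxymethyl)oxolane 8, a meso constitutional isomer of the target in which the (7'S,8'S) pair appears as a cis relation of aryl group and hydroxymethyl arm.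
- Because the C7–O bond is p-hydroxybenzylic, this one bond can be moved under acid catalysis. The problem shrinks to a meso all-cis oxolane and the choice between two enantiotopic C–O bonds.

## Retrosynthesis

**10 ⇒ 8 (through 9).** The bond cut is C7–O9', and C7–O7' is put in its place.
- Of the five ring bonds this is the only p-hydroxybenzylic one, and so the only one that is reversible under catalysis.
- The neighbouring cuts are worse. Cutting O9'–C9' asks for selective activation of one of two primary alcohols in a tetraol with two labile benzylic alcohols. Cutting C7'–C8' or C8–C8' leaves C7' to be made next to a planar carbon.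
- Precursor 8 has the same atoms but a mirror plane. Four stereocentres collapse to one relative pattern (all-cis), and no absolute configuration has to be carried.
- The forward reaction must choose one of two enantiotopic C–O bonds, close with O9' and not with O7', place the C7 aryl group trans to C9, and leave C7'–O7' alone.
- The strain of 8 pays for the step. The trans relation of the C9 and C7' arms in 10 forbids a second ring closure.

**8 ⇒ 7.** No skeletal bond is cut; C9 and C9' are raised to ethyl esters. The esters acidify and flank the furan C–H bonds used earlier, come with a commercial furan, and put no hydrogenolysable allylic-type C–O bond on the ring during the hydrogenation. The forward step is a plain hydride reduction that must not enolise C8/C8'.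

**7 ⇒ 5 (through 6).** The four C–H bonds at C7, C8, C8' and C7' are cut, and the two phenols are masked as benzyl ethers.
- All four stereocentres vanish, and a flat, achiral, aromatic furan remains.
- All-cis is the native outcome of surface hydrogenation of a furan. It is usually unwanted because it is the least stable isomer. Here it is exactly the pattern that (7'S,8'S) demands, and its strain is stored for the key step.
- The forward step must saturate a tetrasubstituted furan without hydrogenolysis of the new benzylic C–O bonds.

**5 ⇒ 2 + 2 + 3 (through 4).** The two aryl–furyl bonds (aryl C1–C7 and aryl C1'–C7') are cut. Three components are joined in one operation around the core. Only the two α-C–H bonds are left on 3, and the product is symmetric, so no regiochemical question arises. A Paal–Knorr route through a diaroylsuccinate would cost several more steps.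

**2 ⇒ 1.** The O–benzyl bond is cut. The phenol must be masked for the palladium step, and the benzyl group leaves later in the hydrogenation without a step of its own.

## Roads not taken

**Alternative 1:** (the most obvious) cut C7'–C8'.
- Forward key step: aldol addition of the lithium enolate of the trans-4,5-disubstituted butyrolactone A1 (C9' as lactone carbonyl) to aldehyde A3, giving aldol A2. The lactone carbonyl is then taken down to the ring CH2 (hydride to the lactol, then silane/Lewis acid), and the groups are unmasked.
- C8 controls the enolate face well (C8' trans). C7', however, is decided in the aldol transition state of a ring-locked E-enolate, where the two carbinol epimers lie close.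
- A1 itself needs an auxiliary or a catalytic asymmetric sequence of several steps.
- The deoxygenation at C9' uses the very Lewis acid/hydride pair that ionises and reduces the C7'–O and C7–O bonds, so extra protection is required.
- The chosen plan never makes C7' next to a planar carbon and has no C9' deoxygenation.

**Alternative 2:** cut C7–O9' and C7'–O7' and join C7 to C7', which leads to the meso cyclobutane diol A4 (syn head-to-head photodimer series).
- Forward key step: one-electron oxidation, strain-driven cleavage of C7–C7', capture of C7 by O9' and of C7' by water.
- It uses the same hidden mirror relation of C8/C8'. C7', however, is made by intermolecular capture of a planar quinone methide, under acyclic 1,2-induction only.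
- The radical-cation opening offers no handle for a chiral catalyst, so a separate desymmetrisation is needed.
- The syn head-to-head dimer needs crystal or template control.
- A stoichiometric oxidant meets the free phenols of the product.
- In the chosen plan C7'–O7' is set by syn hydrogenation and never broken, and the key step is redox-neutral.

**Alternative 3:** cut C7–C8 and C8'–C9'.
- Forward key step: (3+2) cycloaddition of the non-stabilised carbonyl ylide A5 with the (E)-aroylacrylate A6, giving the all-trans oxolane A7. Ketone and ester reduction follow.
- The ring arrives with its substituents. However, the two acceptor groups of A6 polarise the alkene in opposite senses, so the regiochemistry is not secured.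
- The ylide has no binding site for a chiral catalyst, so the product is racemic.
- C7' still has to be set later by a ketone reduction outside the ring.
- The chosen plan avoids all three questions through symmetry.

Key step: step 5

Assumption: the sense of enantiotopic selection by the chiral acid cannot be derived with certainty. Both enantiomers of TRIP are equally available, and the route is written for the one that a first assay shows to deliver 10 as drawn.

## Steps

Step 1
Reactants: 1 4-bromo-2-methoxyphenol
Product: 2 1-(benzyloxy)-4-bromo-2-methoxybenzene
Conditions: BnBr (1.1 equiv), K2CO3, DMF, 25 °C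
Reagents that add atoms: benzyl bromide, BrCc1ccccc1
Why: Williamson ether synthesis on the phenoxide; the benzyl ether masks the acidic phenol during the palladium step and is lost later in the hydrogenation without a step of its own.

Step 2
Reactants: 2 1-(benzyloxy)-4-bromo-2-methoxybenzene (2.3 equiv); 3 diethyl furan-3,4-dicarboxylate
Product: 5 diethyl 2,5-bis(4-benzyloxy-3-methoxyphenyl)furan-3,4-dicarboxylate, via monoarylated furan diester 4 (not isolated)
Conditions: Pd(OAc)2 (5 mol %), PCy3·HBF4 (10 mol %), PivOH (30 mol %), K2CO3 (3 equiv), DMA, 110 °C
Reagents that add atoms: none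
Why: Twofold palladium-catalysed direct C–H arylation (concerted metalation–deprotonation with pivalate as proton shuttle), a three-component union. Only C2–H and C5–H remain on the furan and both are acidified by the ring oxygen and the adjacent ester, so there is no regiochemical question and 4 reacts on at its remaining α-C–H bond.

Step 3
Reactants: 5 diethyl 2,5-bis(4-benzyloxy-3-methoxyphenyl)furan-3,4-dicarboxylate
Product: 7 diethyl (2R,3S,4R,5S)-2,5-bis(4-hydroxy-3-methoxyphenyl)oxolane-3,4-dicarboxylate (meso all-cis), via furan bisphenol 6 (not isolated)
Conditions: H2 (1 bar, then 40 bar), 10 % Pd/C, EtOAc–EtOH 1:1, 25–40 °C, neutral medium, stopped at the calculated uptake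
Reagents that add atoms: none
Why: Heterogeneous hydrogenation: the O-benzyl groups fall first (6), then the flat furan takes up two H2 from the face on which it is adsorbed, as known for 2,5-diaryl-3,4-disubstituted furans and for furan-3,4-dicarboxylates, which give all-cis oxolanes. C7, C8, C8' and C7' are set relative to each other by syn delivery of four H atoms to one face, since after the first H2 the new substituents point away from the metal and the H-bearing face stays the open one; the product is meso. Neutral medium and control of the uptake are meant to spare the new benzylic ring C–O bonds.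

Step 4
Reactants: 7 diethyl (2R,3S,4R,5S)-2,5-bis(4-hydroxy-3-methoxyphenyl)oxolane-3,4-dicarboxylate
Product: 8 [(2R,3R,4S,5S)-2,5-bis(4-hydroxy-3-methoxyphenyl)oxolane-3,4-diyl]dimethanol (meso all-cis)
Conditions: LiAlH4 (5 equiv), THF, −10 → 0 °C, inverse addition; Rochelle salt, then aq NH4Cl to pH 7
Reagents that add atoms: none
Why: Ester-to-alcohol reduction with LiAlH4; adding 7 to excess hydride in the cold lets hydride addition outrun enolisation, so C8/C8' are kept and the ring oxygen β to the esters is not eliminated. The phenols travel as phenoxides and return on neutral work-up; phenolic benzylic ethers and alcohols of lignans are known to pass this reagent.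

Step 5
Reactants: 8 [(2R,3R,4S,5S)-2,5-bis(4-hydroxy-3-methoxyphenyl)oxolane-3,4-diyl]dimethanol
Product: 10 4-[(2S,3R,4S)-4-[(S)-hydroxy(4-hydroxy-3-methoxyphenyl)methyl]-3-(hydroxymethyl)oxolan-2-yl]-2-methoxyphenol (the target), via p-quinone methide 9 (not isolated)
Conditions: TRIP (10 mol %, whichever enantiomer gives the required 7'S configuration), anhydrous CH2Cl2–MeCN 9:1, −20 → 0 °C; Et3N quench before concentration
Reagents that add atoms: none
Why: Proposed new method: the chiral phosphoric acid protonates the ring oxygen O7' of meso 8 and, with push from the para-phenol, one of the two enantiotopic benzylic bonds (C7–O7') breaks to give p-quinone methide 9, in which O7' has become the C7' carbinol without its bond to C7' being touched, so C7', C8' and C8 keep what the hydrogenation gave them. After rotation about C8–C8' the primary hydroxyl O9' adds to C7 of 9 (oxa-1,6-addition, 5-exo-trig closure of the ring O9'–C7–C8–C8'–C9') and the arene is restored. The closest known reaction types are chiral-phosphoric-acid-catalysed 1,6-additions to p-quinone methides made in situ from p-hydroxybenzyl alcohols, acid-catalysed desymmetrising openings of oxetanes and meso-epoxides by internal nucleophiles, and the acid epimerisation of 2,5-diaryloxolane and furofuran lignans at their benzylic carbons; new is their union in a desymmetrising ring transposition of a meso oxolane. The only new stereocentre, C7, is controlled by C8: the aryl group takes the face trans to the C9 arm in the envelope transition state (net inversion at C7), and as this closure is reversible the all-trans ring is also the thermodynamic one. Enantioselection is needed between the C7–O7' and C7'–O7' bonds: the two ionisations give enantiomeric quinone methides, which become diastereomeric when hydrogen-bonded or ion-paired to the chiral phosphate that also serves as general base for the attacking OH, and an ionisation in the mismatched sense can return to 8. Chemoselectivity is secured by the substrate: O9' is primary and leads to an all-trans ring, whereas re-closure by O7' rebuilds a ring with three cis neighbours, O9 could only form an oxetane (4-exo), and a second oxolane from O9 and C7' would be trans-fused. The driving force is the release of the eclipsing strain of four cis substituents, which makes the step downhill, holds the product against return to meso 8 (the only path to racemisation) and should allow conditions so mild that the unstrained benzylic C–O bonds of 10 do not ionise.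

## Compound list

1 | 4-bromo-2-methoxyphenol | COc1cc(Br)ccc1O | starting material
2 | 1-(benzyloxy)-4-bromo-2-methoxybenzene | COc1cc(Br)ccc1OCc1ccccc1 | intermediate
3 | diethyl furan-3,4-dicarboxylate | CCOC(=O)c1cocc1C(=O)OCC | starting material
4 | diethyl 2-(4-benzyloxy-3-methoxyphenyl)furan-3,4-dicarboxylate | CCOC(=O)c1coc(-c2ccc(OCc3ccccc3)c(OC)c2)c1C(=O)OCC | intermediate
5 | diethyl 2,5-bis(4-benzyloxy-3-methoxyphenyl)furan-3,4-dicarboxylate | CCOC(=O)c1c(-c2ccc(OCc3ccccc3)c(OC)c2)oc(-c2ccc(OCc3ccccc3)c(OC)c2)c1C(=O)OCC | intermediate
6 | diethyl 2,5-bis(4-hydroxy-3-methoxyphenyl)furan-3,4-dicarboxylate | CCOC(=O)c1c(-c2ccc(O)c(OC)c2)oc(-c2ccc(O)c(OC)c2)c1C(=O)OCC | intermediate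
7 | diethyl (2R,3S,4R,5S)-2,5-bis(4-hydroxy-3-methoxyphenyl)oxolane-3,4-dicarboxylate (meso, all-cis) | COc1cc(ccc1O)[C@H]2O[C@@H](c3ccc(O)c(OC)c3)[C@@H](C(=O)OCC)[C@H]2C(=O)OCC | intermediate
8 | [(2R,3R,4S,5S)-2,5-bis(4-hydroxy-3-methoxyphenyl)oxolane-3,4-diyl]dimethanol (meso, all-cis) | COc1cc(ccc1O)[C@H]2O[C@@H](c3ccc(O)c(OC)c3)[C@@H](CO)[C@H]2CO | intermediate
9 | 4-[(2R,3S,4S)-4-hydroxy-4-(4-hydroxy-3-methoxyphenyl)-2,3-bis(hydroxymethyl)butylidene]-2-methoxycyclohexa-2,5-dien-1-one | COC1=CC(=C[C@@H](CO)[C@@H](CO)[C@H](O)c2ccc(O)c(OC)c2)C=CC1=O | intermediate
10 | 4-[(2S,3R,4S)-4-[(S)-hydroxy(4-hydroxy-3-methoxyphenyl)methyl]-3-(hydroxymethyl)oxolan-2-yl]-2-methoxyphenol | COc1cc([C@@H](O)[C@@H]2CO[C@H](c3ccc(O)c(OC)c3)[C@H]2CO)ccc1O | target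

## Step count and risks

Total steps: 5. Longest linear sequence: 5 (1 → 2 → 5 → 7 → 8 → 10).

**Step 5 (key step, proposed new method).**
- Most likely failure: weak discrimination between the two enantiotopic C–O bonds, because the substrate offers four OH groups and hence several binding modes to the acid.
- A racemic background isomerisation may add to this, caused by adventitious acid or by the polar co-solvent needed for solubility.
- On longer exposure, ionisation at C7' (epimerisation) and irreversible Friedel–Crafts closure of the quinone methide onto the other arene may set in.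
- Fallback (known chemistry), from 8 back to 10. Lipase-catalysed transesterification of the meso diol (immobilised lipase, vinyl acetate, MTBE–THF), with the enzyme screened for acylation of O9, gives the O9-monoacetate F1. An achiral weak acid (PPTS or diphenyl phosphate, CH2Cl2–MeCN, 0 °C) then triggers the same ring transposition, in which only O9' can close, and gives the 9-O-acetate of the target F2. K2CO3/MeOH at 0 °C gives 10.
- In this variant, ionisation at the benzylic carbon without a partner hydroxyl can only return. Return on the wrong face would erode C7', so the exposure to acid is kept short.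

**Step 3.**
- Most likely failure: saturation of the tetrasubstituted push–pull furan is slow. Either hydrogenolysis of the newly formed p-hydroxybenzylic ring C–O bonds catches up, or the reduction stalls after the first H2.
- Fallback, from 2 back to 7. Twofold Suzuki coupling of 2 with commercial (E)-1,2-bis(pinacolatoboryl)ethene gives the (E)-stilbene F3. Epoxidation with dimethyldioxirane (acetone, −20 °C) gives the racemic trans-epoxide F4.
- Photoinduced electron transfer (1,4-dicyanonaphthalene, hν, MeCN) then opens the C–C bond of F4 to the carbonyl ylide F5. Diethyl maleate takes up F5 in a (3+2) cycloaddition, whose endo adduct is the all-cis dibenzyl diester F6.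
- H2 (1 bar), Pd/C removes only the O-benzyl groups and gives 7.

**Step 2.**
- Most likely failure: slow oxidative addition of the electron-rich bromide, so that the reaction stops after the first arylation or drifts to homocoupling.
- Fallback, from 3 and 2 back to 5. Twofold α-bromination of 3 (Br2, CHCl3, reflux) gives the dibromofuran diester F7. Miyaura borylation of 2 (B2pin2, PdCl2(dppf), KOAc, dioxane) gives the arylboronic ester F8. Twofold Suzuki coupling (Pd(PPh3)4, K2CO3, dioxane–H2O) gives 5.

**Step 4.**
- Most likely failure: aluminium phenoxide formation next to a strained benzylic ether triggers ring opening and hydride capture at C7. Alternatively, basic species enolise the β-alkoxy esters, with epimerisation or β-elimination of the ring oxygen.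
- Fallback, from 5 back to 8. The esters are reduced with LiAlH4 while the ring is still aromatic, where there is no stereocentre, no phenoxide and no β-alkoxy ester. This gives the furan-3,4-dimethanol F9.
- The hydrogenation of step 3 is then run on F9, a 2,5-diarylfuran of the 3,4-dialkyl type. It gives 8 directly under neutral conditions.

## Further compounds

F1 | step 5 | [(2R,3R,4S,5S)-4-(hydroxymethyl)-2,5-bis(4-hydroxy-3-methoxyphenyl)oxolan-3-yl]methyl acetate | COc1cc(ccc1O)[C@H]2O[C@@H](c3ccc(O)c(OC)c3)[C@@H](COC(C)=O)[C@H]2CO
F2 | step 5 | [(2S,3R,4S)-4-[(S)-hydroxy(4-hydroxy-3-methoxyphenyl)methyl]-2-(4-hydroxy-3-methoxyphenyl)oxolan-3-yl]methyl acetate | COc1cc([C@@H](O)[C@@H]2CO[C@H](c3ccc(O)c(OC)c3)[C@H]2COC(C)=O)ccc1O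
F3 | step 3 | (E)-1,2-bis(4-benzyloxy-3-methoxyphenyl)ethene | COc1cc(/C=C/c2ccc(OCc3ccccc3)c(OC)c2)ccc1OCc4ccccc4
F4 | step 3 | rac-trans-2,3-bis(4-benzyloxy-3-methoxyphenyl)oxirane (one enantiomer drawn) | COc1cc(ccc1OCc2ccccc2)[C@H]3O[C@@H]3c4ccc(OCc5ccccc5)c(OC)c4
F5 | step 3 | carbonyl ylide from F4 | COc1cc(ccc1OCc2ccccc2)C=[O+][CH-]c3ccc(OCc4ccccc4)c(OC)c3
F6 | step 3 | diethyl (2R,3S,4R,5S)-2,5-bis(4-benzyloxy-3-methoxyphenyl)oxolane-3,4-dicarboxylate (meso, all-cis) | COc1cc(ccc1OCc2ccccc2)[C@H]3O[C@@H](c4ccc(OCc5ccccc5)c(OC)c4)[C@@H](C(=O)OCC)[C@H]3C(=O)OCC
F7 | step 2 | diethyl 2,5-dibromofuran-3,4-dicarboxylate | CCOC(=O)c1c(Br)oc(Br)c1C(=O)OCC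
F8 | step 2 | 2-(4-benzyloxy-3-methoxyphenyl)-4,4,5,5-tetramethyl-1,3,2-dioxaborolane | COc1cc(ccc1OCc2ccccc2)B3OC(C)(C)C(C)(C)O3
F9 | step 4 | [2,5-bis(4-benzyloxy-3-methoxyphenyl)furan-3,4-diyl]dimethanol | OCc1c(-c2ccc(OCc3ccccc3)c(OC)c2)oc(-c2ccc(OCc3ccccc3)c(OC)c2)c1CO
A1 | alternative 1 | (4R,5S)-5-(4-benzyloxy-3-methoxyphenyl)-4-[(tert-butyldimethylsilyloxy)methyl]oxolan-2-one | O=C1C[C@H](CO[Si](C)(C)C(C)(C)C)[C@H](O1)c2ccc(OCc3ccccc3)c(OC)c2
A2 | alternative 1 | (3R,4R,5S)-3-[(S)-(4-benzyloxy-3-methoxyphenyl)(hydroxy)methyl]-5-(4-benzyloxy-3-methoxyphenyl)-4-[(tert-butyldimethylsilyloxy)methyl]oxolan-2-one | O=C1[C@@H]([C@H](O)c2ccc(OCc3ccccc3)c(OC)c2)[C@H](CO[Si](C)(C)C(C)(C)C)[C@H](O1)c4ccc(OCc5ccccc5)c(OC)c4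
A3 | alternative 1 | 4-benzyloxy-3-methoxybenzaldehyde | COc1cc(C=O)ccc1OCc2ccccc2
A4 | alternative 2 | (1α,2α,3β,4β)-[3,4-bis(4-hydroxy-3-methoxyphenyl)cyclobutane-1,2-diyl]dimethanol (meso) | OC[C@H]1[C@@H](CO)[C@H](c2ccc(O)c(OC)c2)[C@@H]1c3ccc(O)c(OC)c3
A5 | alternative 3 | carbonyl ylide (4-benzyloxy-3-methoxybenzylidene)oxonium methylide | [CH2-][O+]=Cc1ccc(OCc2ccccc2)c(OC)c1
A6 | alternative 3 | methyl (E)-4-(4-benzyloxy-3-methoxyphenyl)-4-oxobut-2-enoate | COC(=O)/C=C/C(=O)c1ccc(OCc2ccccc2)c(OC)c1
A7 | alternative 3 | methyl (2S,3S,4S)-4-(4-benzyloxy-3-methoxybenzoyl)-2-(4-benzyloxy-3-methoxyphenyl)oxolane-3-carboxylate | COC(=O)[C@@H]1[C@@H](c2ccc(OCc3ccccc3)c(OC)c2)OC[C@H]1C(=O)c4ccc(OCc5ccccc5)c(OC)c4
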